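**Plan**
Cuts: first the three O-benzyl bonds of a protected precursor, then C2'-C3' and C1'-C6' of ring B. This leaves a 4-(flavon-8-yl)-1-methoxy-3-siloxybutadiene and a 2-ethynylchromone.
Enabling feature: in ring B (C1'-C6') the C4' hydroxyl is para to C1' (bonded to C2 of the 5-hydroxy-7-methoxychromone) and ortho to C3' (bonded to C8'' of the acacetin unit). A 1-methoxy-3-siloxydiene and an acceptor alkyne give this 1,3,4-pattern after loss of methanol.
The crowded C3'-C8'' bond is never forged between two arenes. It is the C8''-CH2 bond set by Claisen rearrangement of acacetin 7-allyl ether, and the allyl chain is then reworked into the diene.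
Ring order: the three acacetin rings are bought. The second pyranone is closed from 2',6'-dihydroxy-4'-methoxyacetophenone and diethyl oxalate, and its ester becomes the alkyne. Ring B closes last by cycloaddition, then hydrogenolysis.
Stereochemistry: the target has no stereocentre. Only the (1E,3Z) diene geometry matters, E from the oxa-Michael addition and Z from soft enolisation.

Key step: step 14

Assumption: the target SMILES fixes no configuration at the C3'-C8'' axis, so no atroposelection is attempted and axis-derived isomerism of intermediates is ignored.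

**Step 1**
Reactants: 1 acacetin; 2 allyl bromide
Product: 3 7-O-allylacacetin (7-allyloxy-5-hydroxy-2-(4-methoxyphenyl)chromen-4-one)
Conditions: K2CO3, acetone, reflux
Reagents that add atoms: none
Why: Williamson etherification is selective for the acidic 7-OH because the 5-OH is held in a hydrogen bond to the C4 carbonyl.

**Step 2**
Reactants: 3 7-O-allylacacetin
Product: 4 8-allylacacetin (8-allyl-5,7-dihydroxy-2-(4-methoxyphenyl)chromen-4-one)
Conditions: PhNEt2, 200 °C
Reagents that add atoms: none
Why: The thermal aromatic Claisen rearrangement ([3,3] shift, then tautomerisation) moves the allyl group from O7 to the neighbouring C8, the ortho site generally preferred by 7-allyloxy-5-hydroxyflavones, and any 6-allyl isomer is removed by chromatography.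

**Step 3**
Reactants: 4 8-allylacacetin
Product: 5 8-allyl-5,7-bis(benzyloxy)-2-(4-methoxyphenyl)chromen-4-one
Conditions: BnBr, K2CO3, DMF, 80 °C
Reagents that add atoms: benzyl bromide, BrCc1ccccc1
Why: Double Williamson benzylation, heated so that the chelated 5-OH also reacts, masks both phenols against the Grignard reagent and the silyl triflate used later.

**Step 4**
Reactants: 5 8-allyl-5,7-bis(benzyloxy)-2-(4-methoxyphenyl)chromen-4-one
Product: 6 2-[5,7-bis(benzyloxy)-2-(4-methoxyphenyl)-4-oxochromen-8-yl]acetaldehyde
Conditions: OsO4 (cat.), NaIO4, 2,6-lutidine, dioxane-H2O, rt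
Reagents that add atoms: sodium periodate, [Na+].[O-]I(=O)(=O)=O (terminal source of the aldehyde oxygen, relayed by OsO4)
Why: Lemieux-Johnson oxidation cleaves the terminal alkene far faster than the electron-poor, trisubstituted C2=C3 bond of the pyranone, and 2,6-lutidine limits over-oxidation.

**Step 5**
Reactants: 6 arylacetaldehyde; 7 ethynylmagnesium bromide
Product: 8 5,7-bis(benzyloxy)-8-(2-hydroxybut-3-yn-1-yl)-2-(4-methoxyphenyl)chromen-4-one (racemic)
Conditions: THF, -78 to -20 °C; then pH 7 buffer
Reagents that add atoms: none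
Why: Grignard 1,2-addition of the weakly basic alkynyl reagent to the aldehyde at low temperature outruns enolisation and spares the vinylogous-ester carbonyl of the flavone, and the racemic carbinol centre is erased in step 6.

**Step 6**
Reactants: 8 propargylic alcohol
Product: 9 5,7-bis(benzyloxy)-2-(4-methoxyphenyl)-8-(2-oxobut-3-yn-1-yl)chromen-4-one
Conditions: DMP, CH2Cl2, 0 °C to rt
Reagents that add atoms: none
Why: Dess-Martin oxidation of a secondary propargylic alcohol is fast under near-neutral conditions that leave the acidic benzylic CH2 and the benzyl ethers alone.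

**Step 7**
Reactants: 9 ynone
Product: 10 5,7-bis(benzyloxy)-8-[(3E)-4-methoxy-2-oxobut-3-en-1-yl]-2-(4-methoxyphenyl)chromen-4-one
Conditions: MeOH, DABCO (cat.), CH2Cl2, 0 °C
Reagents that add atoms: methanol, CO
Why: Amine-catalysed oxa-Michael addition of methanol to a terminal ynone gives the thermodynamically preferred (E)-β-methoxy enone, and the excess of methanol outcompetes self-addition of the ketone enolate.

**Step 8**
Reactants: 10 (E)-β-methoxy enone
Product: 11 (1E,3Z)-4-[5,7-bis(benzyloxy)-2-(4-methoxyphenyl)-4-oxochromen-8-yl]-1-methoxy-3-(tert-butyldimethylsilyloxy)buta-1,3-diene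
Conditions: TBSOTf, Et3N, Et2O-CH2Cl2, -78 to 0 °C; filtration through Et3N-deactivated silica
Reagents that add atoms: tert-butyldimethylsilyl triflate, CC(C)(C)[Si](C)(C)OS(=O)(=O)C(F)(F)F
Why: Soft enolisation (silyl triflate with a tertiary amine) can deprotonate only the benzylic CH2, and allylic strain places the bulky aryl group cis to the siloxy group, which is the (3Z) isomer with the aryl group on the outside of the s-cis diene.

**Step 9**
Reactants: 12 2',6'-dihydroxy-4'-methoxyacetophenone; 13 diethyl oxalate
Product: 15 ethyl 5-hydroxy-7-methoxy-4-oxochromene-2-carboxylate, via diketo ester 14 (not isolated)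
Conditions: NaOEt, EtOH, reflux; then conc. HCl, EtOH, reflux
Reagents that add atoms: none
Why: Claisen condensation of the acetophenone enolate with the oxalate, followed by acid-catalysed cyclodehydration, is the standard chromone-2-carboxylate synthesis, and the two equivalent phenols make the ring closure unambiguous.

**Step 10**
Reactants: 15 ethyl 5-hydroxy-7-methoxy-4-oxochromene-2-carboxylate
Product: 16 ethyl 5-(benzyloxy)-7-methoxy-4-oxochromene-2-carboxylate
Conditions: BnBr, K2CO3, DMF, 60 °C
Reagents that add atoms: benzyl bromide, BrCc1ccccc1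
Why: Williamson benzylation of the single remaining, chelated phenol removes the only acidic proton that could later destroy the silyl dienol ether.

**Step 11**
Reactants: 16 ethyl 5-(benzyloxy)-7-methoxy-4-oxochromene-2-carboxylate
Product: 17 5-(benzyloxy)-2-(hydroxymethyl)-7-methoxychromen-4-one
Conditions: NaBH4, EtOH-THF, 0 °C
Reagents that add atoms: none
Why: Chemoselective borohydride reduction takes the ester, which is activated by the electron-poor pyranone, while the vinylogous-ester C4 carbonyl is inert at 0 °C, as is known for chromone-2-carboxylates.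

**Step 12**
Reactants: 17 5-(benzyloxy)-2-(hydroxymethyl)-7-methoxychromen-4-one
Product: 18 5-(benzyloxy)-7-methoxy-4-oxochromene-2-carbaldehyde
Conditions: DMP, CH2Cl2, 0 °C to rt
Reagents that add atoms: none
Why: Dess-Martin oxidation stops cleanly at the aldehyde under anhydrous, non-basic conditions that the pyranone tolerates.

**Step 13**
Reactants: 18 5-(benzyloxy)-7-methoxy-4-oxochromene-2-carbaldehyde; 19 (trimethylsilyl)diazomethane
Product: 20 5-(benzyloxy)-2-ethynyl-7-methoxychromen-4-one
Conditions: 19, LDA, THF, -78 °C; then 18, -78 °C to rt; then H2O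
Reagents that add atoms: none
Why: In the Colvin rearrangement the lithiated diazosilane adds at -78 °C to the aldehyde, the most electrophilic carbonyl present, and loss of silanolate and N2 with a 1,2-hydrogen shift gives the terminal alkyne without the methanolic base that could add to the acceptor alkyne.

**Step 14**
Reactants: 11 (1E,3Z)-siloxydiene; 20 5-(benzyloxy)-2-ethynyl-7-methoxychromen-4-one
Product: 23 5,5'',7''-tri-O-benzylputraflavone, via cyclohexadiene adduct 21 (not isolated), via aryl silyl ether 22 (not isolated)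
Conditions: 20 (1.5 equiv), BHT (cat.), 4 Å MS, PhMe (1 M), 130 °C, sealed tube; then 48% aq HF, MeCN-THF, 0 °C to rt
Reagents that add atoms: none
Why: This is a normal-electron-demand, strongly asynchronous [4+2] cycloaddition in which C4 of diene 11, the aryl-bearing and most nucleophilic terminus, bonds to the terminal alkyne carbon of 20, the vinylogous β position of the C4 carbonyl (new C2'-C3' bond), while the methoxy-bearing C1 bonds to the internal alkyne carbon (new C1'-C6' bond). The closest known reaction is the Diels-Alder benzannulation of 1-methoxy-3-siloxybutadienes with propiolates and ynones, which gives phenols bearing the acceptor para to the hydroxyl. Ring B is the only ring closed, and it closes by intermolecular cycloaddition with both new bonds formed in the same event. Adduct 21 carries two transient stereocentres (C3' and C6', cis through suprafacial addition to the diene whose two substituents both point outward) that vanish when HF promotes 1,4-loss of methanol to 22 and then cleaves the silyl ether, so no stereocentre needs control. The step needs the hydroxyl para to the chromone and reaction at the alkyne rather than at either pyranone C2=C3 bond; the first follows from pairing the donor-polarised diene with the acceptor-polarised alkyne, the second because the linear terminal CH is the only acceptor carbon small enough to reach the terminus shielded by the twisted, di-ortho-substituted flavonyl group, whereas both pyranone alkenes are trisubstituted and deactivated by the ring oxygen. The (3Z) geometry keeps the flavonyl group outside the s-cis conformer, which therefore stays accessible, and the sieves take up liberated methanol before it can desilylate unreacted diene.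

**Step 15**
Reactants: 23 5,5'',7''-tri-O-benzylputraflavone
Product: 24 putraflavone
Conditions: H2 (1 atm), Pd/C, THF-MeOH, rt
Reagents that add atoms: none
Why: Catalytic hydrogenolysis cleaves the three benzylic C-O bonds at one atmosphere and room temperature, conditions under which flavone C2=C3 bonds and aryl methyl ethers are normally retained.

**Compound list**
1 | acacetin | COc1ccc(cc1)-c1cc(=O)c2c(O)cc(O)cc2o1 | starting material
2 | allyl bromide | C=CCBr | starting material
3 | 7-O-allylacacetin | COc1ccc(cc1)-c1cc(=O)c2c(O)cc(OCC=C)cc2o1 | intermediate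
4 | 8-allylacacetin | COc1ccc(cc1)-c1cc(=O)c2c(O)cc(O)c(CC=C)c2o1 | intermediate
5 | 8-allyl-5,7-bis(benzyloxy)-2-(4-methoxyphenyl)chromen-4-one | COc1ccc(cc1)-c1cc(=O)c2c(OCc3ccccc3)cc(OCc3ccccc3)c(CC=C)c2o1 | intermediate
6 | 2-[5,7-bis(benzyloxy)-2-(4-methoxyphenyl)-4-oxochromen-8-yl]acetaldehyde | COc1ccc(cc1)-c1cc(=O)c2c(OCc3ccccc3)cc(OCc3ccccc3)c(CC=O)c2o1 | intermediate
7 | ethynylmagnesium bromide | C#C[Mg]Br | starting material
8 | 5,7-bis(benzyloxy)-8-(2-hydroxybut-3-yn-1-yl)-2-(4-methoxyphenyl)chromen-4-one (racemic) | COc1ccc(cc1)-c1cc(=O)c2c(OCc3ccccc3)cc(OCc3ccccc3)c(CC(O)C#C)c2o1 | intermediate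
9 | 5,7-bis(benzyloxy)-2-(4-methoxyphenyl)-8-(2-oxobut-3-yn-1-yl)chromen-4-one | COc1ccc(cc1)-c1cc(=O)c2c(OCc3ccccc3)cc(OCc3ccccc3)c(CC(=O)C#C)c2o1 | intermediate
10 | 5,7-bis(benzyloxy)-8-[(3E)-4-methoxy-2-oxobut-3-en-1-yl]-2-(4-methoxyphenyl)chromen-4-one | CO/C=C/C(=O)Cc1c(OCc2ccccc2)cc(OCc2ccccc2)c2c(=O)cc(-c3ccc(OC)cc3)oc12 | intermediate
11 | (1E,3Z)-4-[5,7-bis(benzyloxy)-2-(4-methoxyphenyl)-4-oxochromen-8-yl]-1-methoxy-3-(tert-butyldimethylsilyloxy)buta-1,3-diene | CO/C=C/C(O[Si](C)(C)C(C)(C)C)=C/c1c(OCc2ccccc2)cc(OCc2ccccc2)c2c(=O)cc(-c3ccc(OC)cc3)oc12 | intermediate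
12 | 2',6'-dihydroxy-4'-methoxyacetophenone | CC(=O)c1c(O)cc(OC)cc1O | starting material
13 | diethyl oxalate | CCOC(=O)C(=O)OCC | starting material
14 | ethyl 4-(2,6-dihydroxy-4-methoxyphenyl)-2,4-dioxobutanoate (not isolated) | CCOC(=O)C(=O)CC(=O)c1c(O)cc(OC)cc1O | intermediate
15 | ethyl 5-hydroxy-7-methoxy-4-oxochromene-2-carboxylate | CCOC(=O)c1cc(=O)c2c(O)cc(OC)cc2o1 | intermediate
16 | ethyl 5-(benzyloxy)-7-methoxy-4-oxochromene-2-carboxylate | CCOC(=O)c1cc(=O)c2c(OCc3ccccc3)cc(OC)cc2o1 | intermediate
17 | 5-(benzyloxy)-2-(hydroxymethyl)-7-methoxychromen-4-one | OCc1cc(=O)c2c(OCc3ccccc3)cc(OC)cc2o1 | intermediate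
18 | 5-(benzyloxy)-7-methoxy-4-oxochromene-2-carbaldehyde | O=Cc1cc(=O)c2c(OCc3ccccc3)cc(OC)cc2o1 | intermediate
19 | (trimethylsilyl)diazomethane | C[Si](C)(C)C=[N+]=[N-] | starting material
20 | 5-(benzyloxy)-2-ethynyl-7-methoxychromen-4-one | C#Cc1cc(=O)c2c(OCc3ccccc3)cc(OC)cc2o1 | intermediate
21 | cis cyclohexa-1,4-diene adduct (racemic, one enantiomer drawn; not isolated): C1' bears the chromon-2-yl group, C3'(H) the flavon-8-yl group, C4' the OTBS group, C6'(H) the OMe group | CO[C@H]1C=C(O[Si](C)(C)C(C)(C)C)[C@@H](c2c(OCc3ccccc3)cc(OCc3ccccc3)c3c(=O)cc(-c4ccc(OC)cc4)oc23)C=C1c1cc(=O)c2c(OCc3ccccc3)cc(OC)cc2o1 | intermediate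
22 | 5,5'',7''-tri-O-benzyl-4'-O-(tert-butyldimethylsilyl)putraflavone (not isolated) | COc1ccc(-c2cc(=O)c3c(OCc4ccccc4)cc(OCc4ccccc4)c(-c4cc(-c5cc(=O)c6c(OCc7ccccc7)cc(OC)cc6o5)ccc4O[Si](C)(C)C(C)(C)C)c3o2)cc1 | intermediate
23 | 5,5'',7''-tri-O-benzylputraflavone | COc1ccc(-c2cc(=O)c3c(OCc4ccccc4)cc(OCc4ccccc4)c(-c4cc(-c5cc(=O)c6c(OCc7ccccc7)cc(OC)cc6o5)ccc4O)c3o2)cc1 | intermediate
24 | putraflavone | COc1ccc(-c2cc(=O)c3c(O)cc(O)c(-c4cc(-c5cc(=O)c6c(O)cc(OC)cc6o5)ccc4O)c3o2)cc1 | target

Total step count: 15. Longest linear sequence: 10 (steps 1-8, 14, 15). The ethynylchromone arm (steps 9-13) runs in parallel.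

**Steps most likely to fail**

Step 14. The alkyne is activated only through the pyranone double bond. The diene terminus that must bond first is flanked by a twisted, di-ortho-substituted aryl group. Cycloaddition may therefore be slower than thermal desilylation or hydrolysis of the diene.

The fallback sets out from 11 (and from 12) and keeps the benzannulation, but builds the pyranone afterwards.
- Diene 11 is heated with methyl propiolate, whose acceptor sits directly on the alkyne. This should give methyl cis-3-[5,7-bis(benzyloxy)-2-(4-methoxyphenyl)-4-oxochromen-8-yl]-4-(tert-butyldimethylsilyloxy)-6-methoxycyclohexa-1,4-diene-1-carboxylate F1.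
- Catalytic camphorsulfonic acid in CH2Cl2 aromatises F1 to methyl 3-[5,7-bis(benzyloxy)-2-(4-methoxyphenyl)-4-oxochromen-8-yl]-4-(tert-butyldimethylsilyloxy)benzoate F2.
- Monobenzylation of 12 (BnBr, K2CO3, acetone) gives 2'-(benzyloxy)-6'-hydroxy-4'-methoxyacetophenone F3.
- The dianion of F3 (LiHMDS, THF) undergoes crossed Claisen condensation with F2. This gives 1-[2-(benzyloxy)-6-hydroxy-4-methoxyphenyl]-3-{3-[5,7-bis(benzyloxy)-2-(4-methoxyphenyl)-4-oxochromen-8-yl]-4-(tert-butyldimethylsilyloxy)phenyl}propane-1,3-dione F4.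
- Cyclodehydration with catalytic p-TsOH in toluene at 80 °C closes the pyranone and comes back to the route at 22, which aqueous HF converts into 23 as in step 14.

Step 2. Migration of the allyl group to C6 instead of C8 would erode regiochemical purity, because both ortho sites lie between two oxygen substituents.

The fallback sets out from 1 and replaces the sigmatropic shift by halogenation and cross-coupling.
- Double benzylation (BnBr, K2CO3, DMF, 80 °C) gives 5,7-bis(benzyloxy)-2-(4-methoxyphenyl)chromen-4-one F5.
- NIS in DMF iodinates C8, the site preferred once O5 is alkylated, to give 5,7-bis(benzyloxy)-8-iodo-2-(4-methoxyphenyl)chromen-4-one F6.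
- Stille coupling with allyltributylstannane (Pd(PPh3)4, DMF, 100 °C) comes back to the route at 5.

Step 13. The lithiated diazo compound may attack the pyranone, or nucleophiles may add to the electrophilic ethynylchromone while the mixture warms. Either process would consume material.

The fallback sets out from 18 and replaces the carbene rearrangement by olefination and elimination.
- Stork-Zhao olefination ((iodomethyl)triphenylphosphonium iodide, NaHMDS, THF, -78 °C) gives 5-(benzyloxy)-2-[(Z)-2-iodovinyl]-7-methoxychromen-4-one F7.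
- The anti-periplanar H and I of F7 are removed by further NaHMDS at -78 °C, followed by a proton quench, which comes back to the route at 20.

**Further compounds**
F1 | step 14 | methyl cis-3-[5,7-bis(benzyloxy)-2-(4-methoxyphenyl)-4-oxochromen-8-yl]-4-(tert-butyldimethylsilyloxy)-6-methoxycyclohexa-1,4-diene-1-carboxylate (racemic, one enantiomer drawn) | CO[C@H]1C=C(O[Si](C)(C)C(C)(C)C)[C@@H](c2c(OCc3ccccc3)cc(OCc3ccccc3)c3c(=O)cc(-c4ccc(OC)cc4)oc23)C=C1C(=O)OC
F2 | step 14 | methyl 3-[5,7-bis(benzyloxy)-2-(4-methoxyphenyl)-4-oxochromen-8-yl]-4-(tert-butyldimethylsilyloxy)benzoate | COC(=O)c1ccc(O[Si](C)(C)C(C)(C)C)c(c1)-c1c(OCc2ccccc2)cc(OCc2ccccc2)c2c(=O)cc(-c3ccc(OC)cc3)oc12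
F3 | step 14 | 2'-(benzyloxy)-6'-hydroxy-4'-methoxyacetophenone | CC(=O)c1c(O)cc(OC)cc1OCc1ccccc1
F4 | step 14 | 1-[2-(benzyloxy)-6-hydroxy-4-methoxyphenyl]-3-{3-[5,7-bis(benzyloxy)-2-(4-methoxyphenyl)-4-oxochromen-8-yl]-4-(tert-butyldimethylsilyloxy)phenyl}propane-1,3-dione | O=C(CC(=O)c1c(O)cc(OC)cc1OCc1ccccc1)c1ccc(O[Si](C)(C)C(C)(C)C)c(c1)-c1c(OCc2ccccc2)cc(OCc2ccccc2)c2c(=O)cc(-c3ccc(OC)cc3)oc12
F5 | step 2 | 5,7-bis(benzyloxy)-2-(4-methoxyphenyl)chromen-4-one | COc1ccc(cc1)-c1cc(=O)c2c(OCc3ccccc3)cc(OCc3ccccc3)cc2o1
F6 | step 2 | 5,7-bis(benzyloxy)-8-iodo-2-(4-methoxyphenyl)chromen-4-one | COc1ccc(cc1)-c1cc(=O)c2c(OCc3ccccc3)cc(OCc3ccccc3)c(I)c2o1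
F7 | step 13 | 5-(benzyloxy)-2-[(Z)-2-iodovinyl]-7-methoxychromen-4-one | I/C=C\c1cc(=O)c2c(OCc3ccccc3)cc(OC)cc2o1
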